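The earlier runs and the new flask are calculated with made-up constants, noise included.

In a one-step world Q meets D and gives G, and a flask slows as Q falls. One chemist holds that view of cedar, the other thinks its D has stopped paying.

- cedar: Q 0.80 M; X 0.80 M; D 2.4 M; the very flask that is asked about, followed so far
- flask: Q 0.80 M; D 2.40 M; X 0.80 M; time 25 h

cedar run (percent of the Q and X together charged)

| time / h | G / % | Q / % |
|---|---|---|
| 1.33 | 37.7 | 21.7 |
| 4.00 | 48.4 | 16.0 |
| 8.00 | 50.7 | 13.4 |
| 10.0 | 52.4 | 14.3 |
| 15.0 | 53.0 | 13.9 |
| 20.0 | 53.2 | 13.2 |
| 25.0 | 53.8 | 11.7 |

(scatter of a reading: 1 percentage point)

- ochre: at 25 h add Q, 50.0% of the amount charged, then wait 8.0 h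
- green: change nothing and wait 8.0 h more
- amber: at 25 h take out 90% of the G then present, then wait 8.0 h

- D is single-handed; Q and X are mirror images of each other, charged as a racemate, each of them at the stated concentration
- what is taken out of G is counted as made
- additions bring no volume worth counting
- the handed part of D does not stay in what it makes, so the products of the two hands are mirror images too

1. G, in percent of the Q and X together first charged, at 25 h
2. which option adds most G ("none" when 2 percentage points or less is all one gets) (ochre / green / amber / none)
3. G present, with what was taken out counted in, in percent of the Q and X together first charged, after ochre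
4. G present, with what was taken out counted in, in percent of the Q and X together first charged, after green

The first chemist reads the clock. From 8.00 h to 25.0 h G rose 3.1 percentage points, so waiting 8.0 h should bring 1.5 points. Ochre raises Q by a factor of 3.14, so it should bring 4.6 points, more than the 2 points needed.

The second chemist answers that from 15.0 h to 25.0 h G rose 0.8 points against a scatter of 1 point, while Q still stood at 11.7%. Q is therefore present, yet G has stalled, and the reagent is the suspect. So she asks what the end state must be and keeps a budget: the yield of D, meaning moles of G at the stall per mole of D charged. The mean of the late readings is 53.3%, which gives a yield of 0.356. As a first estimate, she puts the gain of an option at the yield times the D still there.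

The forecast is her side's: 53.5% now, a little above that mean, 54.8% after ochre, 54% after green, and best none. Its ground: “So the driver has died, most likely because D is spent.”

The flask gives 53.4% now, 53.4% after ochre and 53.4% after green, and best is none, with gains of 0.012 points, 0.011 points and 0.011 points for ochre, green and amber.

    Q ⇌ X (k = 3.10 × 10⁻⁴ s⁻¹)
    D ⇌ Z (K = 0.130, k = 6.84 × 10⁻⁴ s⁻¹)
    D + Q → G (k = 3.06 × 10⁻⁴ L mol⁻¹ s⁻¹)
    2 D → J (k = 1.26 × 10⁻⁴ L mol⁻¹ s⁻¹)
    D + X → L (k = 1.02 × 10⁻⁴ L mol⁻¹ s⁻¹)

At 25.0 h cedar holds D, the limiting reagent, at 0.00937% of its charge, beside L at 20.8% and J at 0.606 M, which the number for G does not show. The estimate on that D gives 0.005 points and green gives 0.011 points, more than the estimate, so the average yield understates what the last D gives, though both are far below 2 points. The clock view holds in cedar before 3.67 h, where G stands 5 points from its value at 25 h. In a neighbour flask charged with 0.96 M of D, the budget gives 21.3%, but that flask reaches 32.3%, a yield of 0.538, with D at 0% and Q at 28.0%.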